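## The problem

The target 26 is a 3,3''-linked biflavanone: two chroman-4-ones joined through their α-carbons. Unit 1 carries a 4-methoxyphenyl group at C2, unit 2 a 4-hydroxyphenyl group at C2''. The four stereocentres are contiguous (C2, C3, C3'', C2''); the configuration is 2S,3R (2,3-trans) in unit 1 and 2''S,3''S (2,3-cis, the less stable arrangement) in unit 2. C3 and C3'' are α to ketones, and C2 and C2'' are benzylic ether carbons β to them, so every centre can be lost by enolisation or retro-oxa-Michael opening under base, strong acid or heat. Only C2 needs control from outside: C3 can follow from C2 (anti alkylation, also the stable result), C3'' from C3 through a conformationally biased enolate, and C2'' from C3'' through a closed aldol transition state. Ring C of unit 2 must then close without touching either new centre. Five phenols must end free while the anisyl methyl ether survives, so the protecting groups must come off by hydrogenolysis or by chelation to a carbonyl. The feature that opens the plan is ring A of unit 1: oxygen at C5, C7 and C8a in a 1,3,5 pattern, with the acyl carbon C4 on C4a, is the footprint of a 1,1,3-trioxygenated butadiene (C5 to C8) added across the C4a=C8a enol-ether bond of a 4-pyranone, with bromine at C4a supplying the oxidation level of the arene.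

## Retrosynthesis

**End game.** The C5 phenol of 26 is traced to its methyl ether 25, and the four other phenols of 25 to the benzyl ethers of 24. Forward, hydrogenolysis comes first and BCl3 second: BCl3 on 24 would also attack benzyl ethers and release benzyl cations next to two phloroglucinol rings. The methyl ether at C5 is the one ether that chelation to C4=O lets BCl3 remove while the anisyl ether stays. Both steps must leave the cis unit untouched.

**Ring C of unit 2.** In 24 the aryl ether bond O1''–C8a'' is cut, giving the β-hydroxy ketone 22 with fluorine at C8a''. Cutting O1''–C2'' instead (chalcone cyclisation) would deliver the stable trans isomer, and a Mitsunobu closure needs a free phenol and inversion at an ionisable benzylic carbon. Attack of the C2'' alkoxide on the fluoroarene keeps the C2''–O bond, so the syn relation in 22 becomes the cis relation in 24. The forward reaction must be faster than retro-aldol cleavage.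

**C2''–C3'' bond.** 22 is cut to ketone 19 and 4-(benzyloxy)benzaldehyde 20. The neighbouring cut, C3–C3'' (coupling of two flavanone enolates), offers no handle on a cis unit. The aldol removes two stereocentres and fourteen carbons at once. It asks for the Z-enolate of the acyclic ketone only, a syn-selective chair transition state, and attack on the enolate face turned away from C2.

**Phenol protection.** 19 is the benzyl ether of phenol 18; the C7 hydroxyl is freed in the ring-forming step and must be masked before enolate chemistry.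

**Ring A of unit 1 (key cut).** In 18 the bonds C4a–C5 and C8–C8a are cut, giving bromopyranone 13 and diene 16. Cuts at C4–C4a, O1–C8a or C2–aryl start from phloroglucinol derivatives and pass through flavanone enolates or ionisable benzylic ethers. This cut instead leaves a monocyclic dihydropyranone whose C2 centre comes from a catalytic hetero-Diels–Alder reaction. It also tells O5 (methyl) from O7 (free) without a separate step. The forward reaction must give one regiochemistry, aromatise by loss of HBr and methanol, and leave C2 and C3 alone.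

**The dienophile.** 13 is cut at C3–CH2 into the bromopyranone 5 and iodoketone 11. The side chain is brought in as the complete aryl ketone, not as an acetate, because an ester would later have to be converted into an aryl ketone beside the C4 ketone, whereas the aryl ketone is only a spectator in the ring-forming step. 5 comes from pyranone 4 by bromination at the enol-ether carbon, done before the electron-rich aryl ketone is present. 4 comes from 4-methoxybenzaldehyde 1 and diene 2 (bonds O1–C6 and C2–C3 of the pyranone).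

**The small fragments.** 11 goes back through chloroketone 10 to aryl bromide 8, fluoroarene 7 and 1,3,5-trifluorobenzene 6 (C–C bond to the ring by bromine–lithium exchange, two C–O bonds by SNAr). Diene 16 is the silyl enol ether of 15, the acetylation product of 1,1-dimethoxyethene 14.

## Roads not taken

Alternative 1: The cut is at C2–aryl and C3–CH2 of unit 1. A monovalent rhodium–bisphosphine catalyst would add (4-methoxyphenyl)zinc chloride A2 to 5,7-bis(benzyloxy)-4H-chromen-4-one A1, and the zinc enolate would be alkylated by 2-bromo-1-[2,4-bis(benzyloxy)-6-fluorophenyl]ethan-1-one A3 anti to the new aryl group, which would give the chromanone A4.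
- Merits: ring A is bought; two bonds and both stereocentres of unit 1 arise in one flask; A4 is the all-benzyl counterpart of 19, so the end game needs no BCl3. In step count and in the mildness of the last step this road is better than the chosen one.
- Weak points: a zinc enolate is a poor nucleophile towards an alkyl halide such as A3, and while it waits it can expel the ring phenoxide, which erodes C2. The peri benzyloxy group at C5 of A1 also crowds the site at which the aryl group of A2 must be delivered.
- What the chosen plan sets against it: C2 comes from a hetero-Diels–Alder reaction of an unhindered aldehyde, and C3 is alkylated as a lithium enolate at low temperature. The price is a longer sequence and an untested annulation, and the fallback for the key step is in essence this road.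

Alternative 2: The cut is at O1–C2 and C3–C4. An α-methoxy ortho-quinone methide, released by acid from 2,4-bis(benzyloxy)-6-hydroxybenzaldehyde A5 and an orthoformate, would add across methyl (E)-4-(4-methoxyphenyl)but-3-enoate A6 under a chiral phosphoric acid, which would give the chroman A7.
- Merits: the route is convergent, and the E-alkene geometry of A6 is translated directly into the 2,3-trans relation. C4 arrives masked as a methyl ether, so turning the ester into the aryl ketone of unit 2 would meet no competing ketone; in that respect it is cleaner than an ester-based version of the present plan.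
- Weak points: A6 is a weakly nucleophilic alkene that can slip into conjugation under acid, and the quinone methide from A5 is stabilised by two alkoxy groups. C4 of A7 must later be oxidised to the ketone beside a doubly activated benzylic C2–H and several benzyl ethers.
- What the chosen plan sets against it: the correct oxidation level at C4 from the start, and an aryl ketone side chain already in place, at the cost of lower convergence.

Alternative 3: The cut is at C4–C4a. Bromine–lithium exchange on the bromoaryl ether lactone A8 would give an aryllithium that attacks the lactone carbonyl, closing ring C of unit 1 and releasing the C2'' hydroxyl in the hydroxy ester A9.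
- Merits: C3, C3'' and C2'' are fixed on a five-membered lactone, where relative configuration is easier to secure than in an open-chain aldol. This is better than the substrate-controlled aldol of the chosen plan. The ketone and the carbinol needed for unit 2 appear in the same step.
- Weak points: A8 requires a long linear sequence, including an aryl ether at a benzylic stereocentre. The aryllithium must choose the lactone over the tert-butyl ester and over acidic C–H bonds. The ester of A9 must still become an aryl ketone beside the C4 ketone and a retro-aldol-prone β-hydroxyl.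
- What the chosen plan sets against it: brevity, and an aryl ketone for unit 2 that never has to be made in the presence of the C4 ketone.

Key step: step 10

## Assumptions

- Atoms of unit 1 (the 4-methoxyphenyl chromanone) are numbered O1 to C8a; those of unit 2 carry double primes.
- The (S)-BINOL complex of tetravalent titanium is taken to give the (S)-pyranone from 4-methoxybenzaldehyde, as with simple aromatic aldehydes; if the sense is opposite, (R)-BINOL is used.

## Route

Step 1
Reactants: 1 4-methoxybenzaldehyde; 2 (E)-1-methoxy-3-(trimethylsilyloxy)buta-1,3-diene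
Product: 4 (S)-2-(4-methoxyphenyl)-2,3-dihydro-4H-pyran-4-one, via O-silylated Mukaiyama aldol adduct 3 (not isolated)
Conditions: Ti(OiPr)4 (10 mol%), (S)-BINOL (20 mol%), 4 Å MS, Et2O, –20 °C; then CF3CO2H, CH2Cl2, 0 °C
Reagents that add atoms: none
Why: Catalytic asymmetric hetero-Diels–Alder reaction running as a Mukaiyama aldol addition followed by acid cyclisation with loss of methanol; the chiral complex formed from Ti(OiPr)4 and (S)-BINOL selects the aldehyde face and so sets C2.

Step 2
Reactants: 4 (S)-2-(4-methoxyphenyl)-2,3-dihydro-4H-pyran-4-one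
Product: 5 (S)-5-bromo-2-(4-methoxyphenyl)-2,3-dihydro-4H-pyran-4-one
Conditions: NBS, CH2Cl2, 0 °C → rt
Reagents that add atoms: N-bromosuccinimide, O=C1CCC(=O)N1Br
Why: Electrophilic α-bromination of the vinylogous ester at its nucleophilic enol-ether carbon; the anisyl ring is far less reactive in CH2Cl2 and C2 is not involved.

Step 3
Reactants: 6 1,3,5-trifluorobenzene
Product: 7 1,3-bis(benzyloxy)-5-fluorobenzene
Conditions: BnOH (2.1 equiv), NaH, NMP, 0 → 100 °C
Reagents that add atoms: benzyl alcohol, OCc1ccccc1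
Why: Twofold SNAr by benzyl oxide; each alkoxy group introduced slows the next substitution, so with two equivalents of alkoxide the reaction should stop once the second fluoride has been replaced.

Step 4
Reactants: 7 1,3-bis(benzyloxy)-5-fluorobenzene
Product: 8 1,5-bis(benzyloxy)-2-bromo-3-fluorobenzene
Conditions: NBS (1.0 equiv), MeCN, 0 °C → rt
Reagents that add atoms: N-bromosuccinimide, O=C1CCC(=O)N1Br
Why: Electrophilic aromatic bromination para to one benzyloxy group and ortho to the other; the position between the two benzyloxy groups is the more hindered one, as in resorcinol diethers.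

Step 5
Reactants: 8 1,5-bis(benzyloxy)-2-bromo-3-fluorobenzene
Product: 10 1-[2,4-bis(benzyloxy)-6-fluorophenyl]-2-chloroethan-1-one, via aryllithium 9 (not isolated)
Conditions: n-BuLi, THF, –78 °C; then ClCH2C(O)N(OMe)Me, –78 °C; aq. NH4Cl
Reagents that add atoms: 2-chloro-N-methoxy-N-methylacetamide, CON(C)C(=O)CCl
Why: Bromine–lithium exchange, faster at –78 °C than benzylic deprotonation or loss of LiF, followed by Weinreb ketone synthesis; the chelated tetrahedral intermediate prevents over-addition and tolerates the α-chloride.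

Step 6
Reactants: 10 1-[2,4-bis(benzyloxy)-6-fluorophenyl]-2-chloroethan-1-one
Product: 11 1-[2,4-bis(benzyloxy)-6-fluorophenyl]-2-iodoethan-1-one
Conditions: NaI, acetone, rt, dark
Reagents that add atoms: sodium iodide, [Na+].[I-]
Why: Finkelstein exchange driven by precipitation of NaCl; the iodide is the more reactive SN2 partner for the enolate alkylation.

Step 7
Reactants: 5 (S)-5-bromo-2-(4-methoxyphenyl)-2,3-dihydro-4H-pyran-4-one; 11 1-[2,4-bis(benzyloxy)-6-fluorophenyl]-2-iodoethan-1-one
Product: 13 (2S,3R)-3-{2-[2,4-bis(benzyloxy)-6-fluorophenyl]-2-oxoethyl}-5-bromo-2-(4-methoxyphenyl)-2,3-dihydro-4H-pyran-4-one, via lithium enolate 12 (not isolated)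
Conditions: LiN(SiMe3)2, THF, –78 °C; then 11, DMPU, –78 → –40 °C; AcOH
Reagents that add atoms: none
Why: Kinetic enolate formation at C3 and SN2 alkylation with an α-iodo ketone whose carbonyl is shielded by two ortho substituents; the electrophile enters anti to the C2 aryl group, which sets C3 trans (also the stable arrangement).

Step 8
Reactants: 14 1,1-dimethoxyethene
Product: 15 4,4-dimethoxybut-3-en-2-one
Conditions: AcCl, Et3N, Et2O, 0 °C → rt
Reagents that add atoms: acetyl chloride, CC(Cl)=O
Why: C-acylation of a ketene acetal at its nucleophilic carbon; the amine removes the proton from the dialkoxycarbenium intermediate before chloride can demethylate it.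

Step 9
Reactants: 15 4,4-dimethoxybut-3-en-2-one
Product: 16 1,1-dimethoxy-3-(trimethylsilyloxy)buta-1,3-diene
Conditions: Me3SiOTf, Et3N, Et2O, 0 °C; distilled and used fresh
Reagents that add atoms: trimethylsilyl trifluoromethanesulfonate, C[Si](C)(C)OS(=O)(=O)C(F)(F)F
Why: Soft enolisation and O-silylation of a methyl ketone; the methyl group is the only enolisable position.

Step 10
Reactants: 13 (2S,3R)-3-{2-[2,4-bis(benzyloxy)-6-fluorophenyl]-2-oxoethyl}-5-bromo-2-(4-methoxyphenyl)-2,3-dihydro-4H-pyran-4-one; 16 1,1-dimethoxy-3-(trimethylsilyloxy)buta-1,3-diene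
Product: 18 (2S,3R)-3-{2-[2,4-bis(benzyloxy)-6-fluorophenyl]-2-oxoethyl}-7-hydroxy-5-methoxy-2-(4-methoxyphenyl)chroman-4-one, via bromo ketal cycloadduct 17 (not isolated)
Conditions: 16 (3 equiv), 2,6-lutidine (2 equiv), toluene, 80 °C, sealed tube; then Et3N, 0 °C → rt; then 1 M HCl, THF, 0 °C
Reagents that add atoms: none
Why: Proposed new method: a normal-electron-demand [4+2] addition in which the CH2 terminus of diene 16, its most nucleophilic carbon, bonds to C8a (the β-carbon of the bromo enone) and the acetal carbon bonds to C4a, either concertedly and asynchronously or as a Mukaiyama–Michael addition followed by closure of the bromo enolate onto the dimethoxycarbenium ion; both paths give the same constitution, 17. The closest known reactions are the Diels–Alder/aromatisation of 1,1-dialkoxy-3-silyloxybutadienes with haloquinones and of silyloxydienes with 3-substituted chromones; a 5-bromo-2,3-dihydro-4H-pyran-4-one has not served as the 2π partner. Ring A is closed by intermolecular annulation, two σ-bonds (C4a–C5 and C8–C8a) forming between the two reactants, so no tethered cyclisation mode has to be met. Aromatisation follows: the C5 ketal ionises with help from the enol ether and loses methanol by 1,4-elimination, triethylamine then removes HBr across C4a–C8a (the bromide is by then allylic and the step is driven by formation of the arene), and acid converts the silyl ether into the C7 phenol. No new stereocentre remains, since C4a and C8a become sp2; C2 and C3 are spectators and their trans relation is also the stable one. The selectivity needed is regiochemical (methoxy at C5, hydroxyl at C7) and rests on the polarity of the partners, the carbonyl and bromine marking C8a as the electrophilic end; the aryl ketone, aryl fluoride and benzyl ethers are inert to a neutral thermal reaction, and lutidine keeps HBr from opening the pyranone at C2.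

Step 11
Reactants: 18 (2S,3R)-3-{2-[2,4-bis(benzyloxy)-6-fluorophenyl]-2-oxoethyl}-7-hydroxy-5-methoxy-2-(4-methoxyphenyl)chroman-4-one
Product: 19 (2S,3R)-7-(benzyloxy)-3-{2-[2,4-bis(benzyloxy)-6-fluorophenyl]-2-oxoethyl}-5-methoxy-2-(4-methoxyphenyl)chroman-4-one
Conditions: BnBr, K2CO3, acetone, rt
Reagents that add atoms: benzyl bromide, BrCc1ccccc1
Why: Williamson etherification of the acidic C7 phenol (para to the C4 carbonyl); carbonate at room temperature does not enolise C3, and the phenoxide lowers the C–H acidity further, so C2 and C3 persist.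

Step 12
Reactants: 19 (2S,3R)-7-(benzyloxy)-3-{2-[2,4-bis(benzyloxy)-6-fluorophenyl]-2-oxoethyl}-5-methoxy-2-(4-methoxyphenyl)chroman-4-one; 20 4-(benzyloxy)benzaldehyde
Product: 22 (2S,3R)-7-(benzyloxy)-3-{(2S,3S)-1-[2,4-bis(benzyloxy)-6-fluorophenyl]-3-[4-(benzyloxy)phenyl]-3-hydroxy-1-oxopropan-2-yl}-5-methoxy-2-(4-methoxyphenyl)chroman-4-one, via Z-boron enolate 21 (not isolated)
Conditions: n-Bu2BOTf (1.2 equiv), i-Pr2NEt, CH2Cl2, –78 → 0 °C; then 20, –78 → –20 °C; pH 7 buffer, MeOH, H2O2, 0 °C
Reagents that add atoms: none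
Why: Boron-mediated aldol reaction through a Zimmerman–Traxler chair: soft enolisation occurs at the unhindered CH2 of the acyclic ketone (not at the tertiary C3–H of the electron-rich chromanone) and gives the Z-enolate, hence the syn relation C3''/C2''. In the enolate the C3–H bond eclipses the double bond to avoid allylic 1,3-strain with the boryloxy group, C2 with its aryl group covers one face, and the aldehyde should add to the other, which gives 3''S and therefore 2''S.

Step 13
Reactants: 22 (2S,3R)-7-(benzyloxy)-3-{(2S,3S)-1-[2,4-bis(benzyloxy)-6-fluorophenyl]-3-[4-(benzyloxy)phenyl]-3-hydroxy-1-oxopropan-2-yl}-5-methoxy-2-(4-methoxyphenyl)chroman-4-one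
Product: 24 (2S,3R)-7-(benzyloxy)-3-{(2S,3S)-5,7-bis(benzyloxy)-2-[4-(benzyloxy)phenyl]-4-oxochroman-3-yl}-5-methoxy-2-(4-methoxyphenyl)chroman-4-one, via potassium alkoxide 23 (not isolated)
Conditions: KN(SiMe3)2 (1.0 equiv), THF, –78 → 0 °C; AcOH
Reagents that add atoms: none
Why: Intramolecular SNAr (addition–elimination through a Meisenheimer complex stabilised by the ortho ketone) closing a six-membered ring; the C2''–O bond is not broken, so the syn adduct gives the cis ring with retention. The single equivalent of base ends as KF, leaving nothing to epimerise C3''.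

Step 14
Reactants: 24 (2S,3R)-7-(benzyloxy)-3-{(2S,3S)-5,7-bis(benzyloxy)-2-[4-(benzyloxy)phenyl]-4-oxochroman-3-yl}-5-methoxy-2-(4-methoxyphenyl)chroman-4-one
Product: 25 (2S,3R)-3-[(2S,3S)-5,7-dihydroxy-2-(4-hydroxyphenyl)-4-oxochroman-3-yl]-7-hydroxy-5-methoxy-2-(4-methoxyphenyl)chroman-4-one
Conditions: H2 (1 atm), Pd/C, EtOAc–MeOH, rt
Reagents that add atoms: none
Why: Hydrogenolysis of four aryl benzyl ethers under neutral conditions; methyl ethers, the ketones and the four stereocentres are not affected.

Step 15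
Reactants: 25 (2S,3R)-3-[(2S,3S)-5,7-dihydroxy-2-(4-hydroxyphenyl)-4-oxochroman-3-yl]-7-hydroxy-5-methoxy-2-(4-methoxyphenyl)chroman-4-one
Product: 26 (2S,3R)-3-[(2S,3S)-5,7-dihydroxy-2-(4-hydroxyphenyl)-4-oxochroman-3-yl]-5,7-dihydroxy-2-(4-methoxyphenyl)chroman-4-one
Conditions: BCl3 (excess), CH2Cl2, –78 → 0 °C; then MeOH, aq. NaHCO3
Reagents that add atoms: none
Why: Chelation-controlled demethylation: boron bound between the C4 carbonyl and the peri C5 oxygen delivers chloride to that methyl group only; the anisyl methyl ether has no such chelate and stays.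

## Compound list

1 | 4-methoxybenzaldehyde | COc1ccc(C=O)cc1 | starting material
2 | (E)-1-methoxy-3-(trimethylsilyloxy)buta-1,3-diene | CO/C=C/C(=C)O[Si](C)(C)C | starting material
3 | (S,E)-1-methoxy-5-(4-methoxyphenyl)-5-(trimethylsilyloxy)pent-1-en-3-one | CO/C=C/C(=O)C[C@H](O[Si](C)(C)C)c1ccc(OC)cc1 | intermediate
4 | (S)-2-(4-methoxyphenyl)-2,3-dihydro-4H-pyran-4-one | COc1ccc([C@H]2OC=CC(=O)C2)cc1 | intermediate
5 | (S)-5-bromo-2-(4-methoxyphenyl)-2,3-dihydro-4H-pyran-4-one | COc1ccc([C@H]2OC=C(Br)C(=O)C2)cc1 | intermediate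
6 | 1,3,5-trifluorobenzene | Fc1cc(F)cc(F)c1 | starting material
7 | 1,3-bis(benzyloxy)-5-fluorobenzene | Fc1cc(OCc2ccccc2)cc(OCc2ccccc2)c1 | intermediate
8 | 1,5-bis(benzyloxy)-2-bromo-3-fluorobenzene | Fc1cc(OCc2ccccc2)cc(OCc2ccccc2)c1Br | intermediate
9 | [2,4-bis(benzyloxy)-6-fluorophenyl]lithium | [Li]c1c(F)cc(OCc2ccccc2)cc1OCc1ccccc1 | intermediate
10 | 1-[2,4-bis(benzyloxy)-6-fluorophenyl]-2-chloroethan-1-one | O=C(CCl)c1c(F)cc(OCc2ccccc2)cc1OCc1ccccc1 | intermediate
11 | 1-[2,4-bis(benzyloxy)-6-fluorophenyl]-2-iodoethan-1-one | O=C(CI)c1c(F)cc(OCc2ccccc2)cc1OCc1ccccc1 | intermediate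
12 | lithium (S)-5-bromo-2-(4-methoxyphenyl)-2H-pyran-4-olate | COc1ccc([C@H]2OC=C(Br)C(O[Li])=C2)cc1 | intermediate
13 | (2S,3R)-3-{2-[2,4-bis(benzyloxy)-6-fluorophenyl]-2-oxoethyl}-5-bromo-2-(4-methoxyphenyl)-2,3-dihydro-4H-pyran-4-one | COc1ccc([C@H]2OC=C(Br)C(=O)[C@@H]2CC(=O)c2c(F)cc(OCc3ccccc3)cc2OCc2ccccc2)cc1 | intermediate
14 | 1,1-dimethoxyethene | COC(=C)OC | starting material
15 | 4,4-dimethoxybut-3-en-2-one | COC(OC)=CC(C)=O | intermediate
16 | 1,1-dimethoxy-3-(trimethylsilyloxy)buta-1,3-diene | COC(OC)=CC(=C)O[Si](C)(C)C | intermediate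
17 | (2S,3R)-3-{2-[2,4-bis(benzyloxy)-6-fluorophenyl]-2-oxoethyl}-4a-bromo-5,5-dimethoxy-2-(4-methoxyphenyl)-7-(trimethylsilyloxy)-2,3,4a,5,8,8a-hexahydro-4H-chromen-4-one (ring-fusion isomers) | COc1ccc([C@H]2OC3CC(O[Si](C)(C)C)=CC(OC)(OC)C3(Br)C(=O)[C@@H]2CC(=O)c2c(F)cc(OCc3ccccc3)cc2OCc2ccccc2)cc1 | intermediate
18 | (2S,3R)-3-{2-[2,4-bis(benzyloxy)-6-fluorophenyl]-2-oxoethyl}-7-hydroxy-5-methoxy-2-(4-methoxyphenyl)chroman-4-one | COc1ccc([C@H]2Oc3cc(O)cc(OC)c3C(=O)[C@@H]2CC(=O)c2c(F)cc(OCc3ccccc3)cc2OCc2ccccc2)cc1 | intermediate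
19 | (2S,3R)-7-(benzyloxy)-3-{2-[2,4-bis(benzyloxy)-6-fluorophenyl]-2-oxoethyl}-5-methoxy-2-(4-methoxyphenyl)chroman-4-one | COc1ccc([C@H]2Oc3cc(OCc4ccccc4)cc(OC)c3C(=O)[C@@H]2CC(=O)c2c(F)cc(OCc3ccccc3)cc2OCc2ccccc2)cc1 | intermediate
20 | 4-(benzyloxy)benzaldehyde | O=Cc1ccc(OCc2ccccc2)cc1 | starting material
21 | (Z)-dibutylboron enolate of 19 | COc1ccc([C@H]2Oc3cc(OCc4ccccc4)cc(OC)c3C(=O)[C@@H]2/C=C(\OB(CCCC)CCCC)c2c(F)cc(OCc3ccccc3)cc2OCc2ccccc2)cc1 | intermediate
22 | (2S,3R)-7-(benzyloxy)-3-{(2S,3S)-1-[2,4-bis(benzyloxy)-6-fluorophenyl]-3-[4-(benzyloxy)phenyl]-3-hydroxy-1-oxopropan-2-yl}-5-methoxy-2-(4-methoxyphenyl)chroman-4-one | COc1ccc([C@H]2Oc3cc(OCc4ccccc4)cc(OC)c3C(=O)[C@@H]2[C@@H]([C@H](O)c2ccc(OCc3ccccc3)cc2)C(=O)c2c(F)cc(OCc3ccccc3)cc2OCc2ccccc2)cc1 | intermediate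
23 | potassium alkoxide of 22 | COc1ccc([C@H]2Oc3cc(OCc4ccccc4)cc(OC)c3C(=O)[C@@H]2[C@@H]([C@H]([O-])c2ccc(OCc3ccccc3)cc2)C(=O)c2c(F)cc(OCc3ccccc3)cc2OCc2ccccc2)cc1.[K+] | intermediate
24 | (2S,3R)-7-(benzyloxy)-3-{(2S,3S)-5,7-bis(benzyloxy)-2-[4-(benzyloxy)phenyl]-4-oxochroman-3-yl}-5-methoxy-2-(4-methoxyphenyl)chroman-4-one | COc1ccc([C@H]2Oc3cc(OCc4ccccc4)cc(OC)c3C(=O)[C@@H]2[C@@H]2C(=O)c3c(OCc4ccccc4)cc(OCc4ccccc4)cc3O[C@@H]2c2ccc(OCc3ccccc3)cc2)cc1 | intermediate
25 | (2S,3R)-3-[(2S,3S)-5,7-dihydroxy-2-(4-hydroxyphenyl)-4-oxochroman-3-yl]-7-hydroxy-5-methoxy-2-(4-methoxyphenyl)chroman-4-one | COc1ccc([C@H]2Oc3cc(O)cc(OC)c3C(=O)[C@@H]2[C@@H]2C(=O)c3c(O)cc(O)cc3O[C@@H]2c2ccc(O)cc2)cc1 | intermediate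
26 | (2S,3R)-3-[(2S,3S)-5,7-dihydroxy-2-(4-hydroxyphenyl)-4-oxochroman-3-yl]-5,7-dihydroxy-2-(4-methoxyphenyl)chroman-4-one | COc1ccc([C@H]2Oc3cc(O)cc(O)c3C(=O)[C@@H]2[C@@H]2C(=O)c3c(O)cc(O)cc3O[C@@H]2c2ccc(O)cc2)cc1 | target

## Step count and risks

Total: 15 steps. Longest linear sequence: 11 steps (6 → 7 → 8 → 10 → 11 → 13 → 18 → 19 → 22 → 24 → 25 → 26); the branch from aldehyde 1 is 9 steps.

**Step 10 (key step).**
- What may go wrong: the vinylogous ester may be too electron-rich to engage the diene before the diene decomposes. The adduct may stall before dehydrobromination, because H-8a is not acidic and sits cis to bromine. Base or HBr may open the pyranone at C2 and erode the stereocentre.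
- Fallback, by known chemistry, from iodoketone 11 back to 19: ring A is bought instead of built. 5,7-Dihydroxy-4H-chromen-4-one is benzylated at O7 (BnBr, K2CO3, acetone) to 7-(benzyloxy)-5-hydroxy-4H-chromen-4-one F1 and methylated at O5 (MeI, K2CO3, DMF) to 7-(benzyloxy)-5-methoxy-4H-chromen-4-one F2. Catalytic asymmetric conjugate addition of (4-methoxyphenyl)boronic acid (Pd(OCOCF3)2, a divalent palladium salt, with a chiral pyridine–oxazoline ligand; a known reaction class for chromones) gives (S)-7-(benzyloxy)-5-methoxy-2-(4-methoxyphenyl)chroman-4-one F3. Its lithium enolate (LiN(SiMe3)2, THF, –78 °C) is alkylated with 11 anti to the aryl group, giving 19.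

**Step 13.**
- What may go wrong: the potassium alkoxide may fragment by retro-aldol cleavage and recombine before it attacks the fluoroarene, scrambling C2'' and C3''. Residual base may epimerise the cis product to trans.
- Fallback, from bromopyranone 5 back to 24, closing the ring without any alkoxide: commercial 1-[2,4,6-tris(benzyloxy)phenyl]ethan-1-one is brominated (PhNMe3Br3, THF) to 2-bromo-1-[2,4,6-tris(benzyloxy)phenyl]ethan-1-one F4. Alkylation of enolate 12 with it gives (2S,3R)-5-bromo-2-(4-methoxyphenyl)-3-{2-oxo-2-[2,4,6-tris(benzyloxy)phenyl]ethyl}-2,3-dihydro-4H-pyran-4-one F5. The annulation with 16 then gives (2S,3R)-7-hydroxy-5-methoxy-2-(4-methoxyphenyl)-3-{2-oxo-2-[2,4,6-tris(benzyloxy)phenyl]ethyl}chroman-4-one F6, and benzylation gives (2S,3R)-7-(benzyloxy)-5-methoxy-2-(4-methoxyphenyl)-3-{2-oxo-2-[2,4,6-tris(benzyloxy)phenyl]ethyl}chroman-4-one F7. An anti-selective aldol reaction with 20 through the E-enolate ((c-C6H11)2BCl, Et3N), for which the same facial bias is expected, gives (2S,3R)-7-(benzyloxy)-3-{(2S,3R)-3-[4-(benzyloxy)phenyl]-3-hydroxy-1-oxo-1-[2,4,6-tris(benzyloxy)phenyl]propan-2-yl}-5-methoxy-2-(4-methoxyphenyl)chroman-4-one F8. MgBr2·OEt2 removes only a benzyl group ortho to the ketone, giving (2S,3R)-7-(benzyloxy)-3-{(2S,3R)-1-[2,4-bis(benzyloxy)-6-hydroxyphenyl]-3-[4-(benzyloxy)phenyl]-3-hydroxy-1-oxopropan-2-yl}-5-methoxy-2-(4-methoxyphenyl)chroman-4-one F9. Mitsunobu closure (PPh3, diisopropyl azodicarboxylate) with inversion at C2'' then gives 24.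

**Step 12.**
- What may go wrong: facial selectivity may be poor, since the bias comes only from the conformation about C3–C3''. The boron triflate may enolise the chromanone ketone instead. The hindered, twisted aryl ketone may give a mixed enolate geometry and lose syn selectivity.
- Fallback, from 19 back to 22, replacing substrate control by catalyst control: 19 is converted (Me3SiOTf, Et3N) into (2S,3R)-7-(benzyloxy)-3-{(Z)-2-[2,4-bis(benzyloxy)-6-fluorophenyl]-2-(trimethylsilyloxy)ethenyl}-5-methoxy-2-(4-methoxyphenyl)chroman-4-one F10. This undergoes a Mukaiyama aldol reaction with 20 under a tartrate-derived acyloxyborane catalyst (from mono(2,6-diisopropoxybenzoyl)tartaric acid and BH3·THF). That catalyst class gives syn adducts through an open transition state whatever the enol ether geometry. The tartrate antipode is chosen for attack on the required face, and acidic work-up gives 22.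

**Step 7.**
- What may go wrong: the bromo enolate may open by β-elimination of the ring oxygen. The α-iodo ketone may transfer a proton or iodine to the enolate instead of alkylating it.
- Fallback, from pyranone 4 back to 13, forming the aryl ketone after a simple allylation: the enolate of 4 is allylated (LiN(SiMe3)2; allyl bromide) to (2S,3R)-2-(4-methoxyphenyl)-3-(prop-2-en-1-yl)-2,3-dihydro-4H-pyran-4-one F11, which NBS converts into (2S,3R)-5-bromo-2-(4-methoxyphenyl)-3-(prop-2-en-1-yl)-2,3-dihydro-4H-pyran-4-one F12. Lemieux–Johnson cleavage (OsO4 cat., NaIO4, 2,6-lutidine) gives 2-[(2S,3R)-5-bromo-2-(4-methoxyphenyl)-4-oxo-3,4-dihydro-2H-pyran-3-yl]acetaldehyde F13. The aryl group of 9, transmetalated with MgBr2·OEt2, adds to the aldehyde at –78 °C to give (2S,3R)-3-{2-[2,4-bis(benzyloxy)-6-fluorophenyl]-2-hydroxyethyl}-5-bromo-2-(4-methoxyphenyl)-2,3-dihydro-4H-pyran-4-one F14. Dess–Martin oxidation then gives 13.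

## Further compounds

F1 | step 10 | 7-(benzyloxy)-5-hydroxy-4H-chromen-4-one | O=c1ccoc2cc(OCc3ccccc3)cc(O)c12
F2 | step 10 | 7-(benzyloxy)-5-methoxy-4H-chromen-4-one | O=c1ccoc2cc(OCc3ccccc3)cc(OC)c12
F3 | step 10 | (S)-7-(benzyloxy)-5-methoxy-2-(4-methoxyphenyl)chroman-4-one | COc1ccc([C@H]2Oc3cc(OCc4ccccc4)cc(OC)c3C(=O)C2)cc1
F4 | step 13 | 2-bromo-1-[2,4,6-tris(benzyloxy)phenyl]ethan-1-one | O=C(CBr)c1c(OCc2ccccc2)cc(OCc2ccccc2)cc1OCc1ccccc1
F5 | step 13 | (2S,3R)-5-bromo-2-(4-methoxyphenyl)-3-{2-oxo-2-[2,4,6-tris(benzyloxy)phenyl]ethyl}-2,3-dihydro-4H-pyran-4-one | COc1ccc([C@H]2OC=C(Br)C(=O)[C@@H]2CC(=O)c2c(OCc3ccccc3)cc(OCc3ccccc3)cc2OCc2ccccc2)cc1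
F6 | step 13 | (2S,3R)-7-hydroxy-5-methoxy-2-(4-methoxyphenyl)-3-{2-oxo-2-[2,4,6-tris(benzyloxy)phenyl]ethyl}chroman-4-one | COc1ccc([C@H]2Oc3cc(O)cc(OC)c3C(=O)[C@@H]2CC(=O)c2c(OCc3ccccc3)cc(OCc3ccccc3)cc2OCc2ccccc2)cc1
F7 | step 13 | (2S,3R)-7-(benzyloxy)-5-methoxy-2-(4-methoxyphenyl)-3-{2-oxo-2-[2,4,6-tris(benzyloxy)phenyl]ethyl}chroman-4-one | COc1ccc([C@H]2Oc3cc(OCc4ccccc4)cc(OC)c3C(=O)[C@@H]2CC(=O)c2c(OCc3ccccc3)cc(OCc3ccccc3)cc2OCc2ccccc2)cc1
F8 | step 13 | (2S,3R)-7-(benzyloxy)-3-{(2S,3R)-3-[4-(benzyloxy)phenyl]-3-hydroxy-1-oxo-1-[2,4,6-tris(benzyloxy)phenyl]propan-2-yl}-5-methoxy-2-(4-methoxyphenyl)chroman-4-one | COc1ccc([C@H]2Oc3cc(OCc4ccccc4)cc(OC)c3C(=O)[C@@H]2[C@@H]([C@@H](O)c2ccc(OCc3ccccc3)cc2)C(=O)c2c(OCc3ccccc3)cc(OCc3ccccc3)cc2OCc2ccccc2)cc1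
F9 | step 13 | (2S,3R)-7-(benzyloxy)-3-{(2S,3R)-1-[2,4-bis(benzyloxy)-6-hydroxyphenyl]-3-[4-(benzyloxy)phenyl]-3-hydroxy-1-oxopropan-2-yl}-5-methoxy-2-(4-methoxyphenyl)chroman-4-one | COc1ccc([C@H]2Oc3cc(OCc4ccccc4)cc(OC)c3C(=O)[C@@H]2[C@@H]([C@@H](O)c2ccc(OCc3ccccc3)cc2)C(=O)c2c(O)cc(OCc3ccccc3)cc2OCc2ccccc2)cc1
F10 | step 12 | (2S,3R)-7-(benzyloxy)-3-{(Z)-2-[2,4-bis(benzyloxy)-6-fluorophenyl]-2-(trimethylsilyloxy)ethenyl}-5-methoxy-2-(4-methoxyphenyl)chroman-4-one | COc1ccc([C@H]2Oc3cc(OCc4ccccc4)cc(OC)c3C(=O)[C@@H]2/C=C(\O[Si](C)(C)C)c2c(F)cc(OCc3ccccc3)cc2OCc2ccccc2)cc1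
F11 | step 7 | (2S,3R)-2-(4-methoxyphenyl)-3-(prop-2-en-1-yl)-2,3-dihydro-4H-pyran-4-one | COc1ccc([C@H]2OC=CC(=O)[C@@H]2CC=C)cc1
F12 | step 7 | (2S,3R)-5-bromo-2-(4-methoxyphenyl)-3-(prop-2-en-1-yl)-2,3-dihydro-4H-pyran-4-one | COc1ccc([C@H]2OC=C(Br)C(=O)[C@@H]2CC=C)cc1
F13 | step 7 | 2-[(2S,3R)-5-bromo-2-(4-methoxyphenyl)-4-oxo-3,4-dihydro-2H-pyran-3-yl]acetaldehyde | COc1ccc([C@H]2OC=C(Br)C(=O)[C@@H]2CC=O)cc1
F14 | step 7 | (2S,3R)-3-{2-[2,4-bis(benzyloxy)-6-fluorophenyl]-2-hydroxyethyl}-5-bromo-2-(4-methoxyphenyl)-2,3-dihydro-4H-pyran-4-one (carbinol epimers) | COc1ccc([C@H]2OC=C(Br)C(=O)[C@@H]2CC(O)c2c(F)cc(OCc3ccccc3)cc2OCc2ccccc2)cc1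
A1 | alternative 1 | 5,7-bis(benzyloxy)-4H-chromen-4-one | O=c1ccoc2cc(OCc3ccccc3)cc(OCc3ccccc3)c12
A2 | alternative 1 | (4-methoxyphenyl)zinc chloride | COc1ccc([Zn]Cl)cc1
A3 | alternative 1 | 2-bromo-1-[2,4-bis(benzyloxy)-6-fluorophenyl]ethan-1-one | O=C(CBr)c1c(F)cc(OCc2ccccc2)cc1OCc1ccccc1
A4 | alternative 1 | (2S,3R)-5,7-bis(benzyloxy)-3-{2-[2,4-bis(benzyloxy)-6-fluorophenyl]-2-oxoethyl}-2-(4-methoxyphenyl)chroman-4-one | COc1ccc([C@H]2Oc3cc(OCc4ccccc4)cc(OCc4ccccc4)c3C(=O)[C@@H]2CC(=O)c2c(F)cc(OCc3ccccc3)cc2OCc2ccccc2)cc1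
A5 | alternative 2 | 2,4-bis(benzyloxy)-6-hydroxybenzaldehyde | O=Cc1c(O)cc(OCc2ccccc2)cc1OCc1ccccc1
A6 | alternative 2 | methyl (E)-4-(4-methoxyphenyl)but-3-enoate | COC(=O)C/C=C/c1ccc(OC)cc1
A7 | alternative 2 | methyl 2-[5,7-bis(benzyloxy)-4-methoxy-2-(4-methoxyphenyl)chroman-3-yl]acetate (2,3-trans-3,4-trans) | COc1ccc([C@H]2Oc3cc(OCc4ccccc4)cc(OCc4ccccc4)c3[C@@H](OC)[C@@H]2CC(=O)OC)cc1
A8 | alternative 3 | tert-butyl 2-[4-(benzyloxy)phenyl]-4-{[3,5-bis(benzyloxy)-2-bromophenoxy](4-methoxyphenyl)methyl}-5-oxotetrahydrofuran-3-carboxylate (configuration as in the SMILES) | COc1ccc([C@@H](Oc2cc(OCc3ccccc3)cc(OCc3ccccc3)c2Br)[C@@H]2C(=O)O[C@H](c3ccc(OCc4ccccc4)cc3)[C@H]2C(=O)OC(C)(C)C)cc1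
A9 | alternative 3 | tert-butyl 3-[4-(benzyloxy)phenyl]-3-hydroxy-2-[(2S,3R)-5,7-bis(benzyloxy)-2-(4-methoxyphenyl)-4-oxochroman-3-yl]propanoate | COc1ccc([C@H]2Oc3cc(OCc4ccccc4)cc(OCc4ccccc4)c3C(=O)[C@@H]2[C@H](C(=O)OC(C)(C)C)[C@H](O)c2ccc(OCc3ccccc3)cc2)cc1
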